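The easy step is the starting-material column. In west it reads 0% at 3.00 min and in north 0.1%, within scatter of zero, yet product stands at just 8.8% and 8.0%. In west 91 percentage points of the charge then stands in neither column, an unseen pool, and the steady climb of product points to that pool as its source.

common to all: starting material 0.66 M
- west: protic impurity 0.0086 M; run made earlier
- north: protic impurity 0.082 M; run made earlier
- alder: protic impurity 0.0120 M; time 10 min
- cedar: protic impurity 0.0400 M; time 10 min
- oak: protic impurity 0.120 M; time 10 min

| run | time / min | product / % | starting material / % |
|---|---|---|---|
| west | 1.33 | 3.2 | 3.0 |
| west | 3.00 | 8.8 | 0 |
| west | 4.00 | 11.9 | 0 |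
| west | 6.00 | 17.6 | 0.5 |
| west | 8.00 | 23.3 | 0.1 |
| north | 1.33 | 2.9 | 1.8 |
| north | 3.00 | 8.0 | 0.1 |
| north | 4.00 | 10.4 | 0 |
| north | 6.00 | 16.4 | 0.1 |
| north | 8.00 | 21.6 | 0.1 |

(readings scatter by 0.3 percentage points)

- the numbers in the tables scatter with a standard deviation of 0.3 percentage points
- "hardly changes" means that all values lie within two and a half points (for a concentration: within two and a half percent of the largest)

1. amount of product at the end, in percent of the starting material charged for alder, cedar, oak, in this order
2. the course of these numbers from the first flask to the last (rises, then falls / falls all the way / rises all the way / hardly changes / falls, then rises)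

Reading west down its rows, product climbs at 0.0290 /min, as a fraction of the charge, between 3.00 min and 8.00 min. Over that stretch the pool, taken as the charge minus product, averages 0.840 of the charge. The impurity in west amounts to 0.0130 of the charge, so it is set aside here. Dividing gives the drain constant, the fraction of the pool turned into product per minute: 0.0345 /min.

My reckoning goes round twice. The straight line carries west from 23.3% to 29.1% at 10 min. But the pool has shrunk by 8.00 min, so putting that smaller pool back in gives 28.4%, lower than the line.

Reading west against north, the last row of north holds 0.927 of the product of west, with extra impurity equal to 0.111 of the charge. As a reading, each unit of extra impurity costs 0.656 of a unit of pool. Scaled in a straight line, this gives 28.3%, 27.5% and 25.3% for alder, cedar and oak, a fall of 3.0 points.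

The forecast, working from “a nearly zero-order rate”, gives 29%, 28.1% and 26%, and its course falls all the way. It has the same direction as my reckoning, with each value higher .

Alder, cedar and oak give 28.2%, 27.2% and 24.7%, so the course falls all the way, and the forecast stands within its margin.

    starting material → intermediate (k = 2.70 /min)
    intermediate → product (k = 0.0350 /min)
    starting material + protic impurity → quenched substrate (k = 6.90 /M/min)

Oak holds 61.4% of the charge as intermediate, the resting state, at 10.0 min. Draining that at 0.0345 /min until 100 min leaves 2.75%, and the oak flask then holds 2.63%.

(The readings stem from a simulated flask on assumed constants; noise was put on by code.)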